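A small charge of initiator has to start the chains, yet the monomer in chains of amber stands still near 70.1% of the free monomer charged and that of violet near 89.5%.

common to all: impurity 4.1 mM
- amber: free monomer 0.034 M; transfer agent 5 mM; initiator 3 mM; run made earlier
- violet: free monomer 0.13 M; transfer agent 5 mM; initiator 3 mM; run made earlier
- east: free monomer 0.050 M; transfer agent 5.00 mM; initiator 3.0 mM; time 80 min
- north-east: free monomer 0.15 M; transfer agent 5.00 mM; initiator 3.0 mM; time 80 min

| run | time / min | monomer in chains / % |
|---|---|---|
| amber | 4.00 | 40.7 |
| amber | 10.0 | 58.7 |
| amber | 20.0 | 68.5 |
| amber | 30.0 | 70.3 |
| amber | 40.0 | 70.1 |
| violet | 8.00 | 74.0 |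
| violet | 15.0 | 84.1 |
| violet | 25.0 | 87.7 |
| violet | 30.0 | 88.6 |
| violet | 40.0 | 89.5 |

(readings scatter by 0.3 percentage points)
- the average divides the monomer in chains by the number of chains begun, living and dead together
- on the list of suspects stand: free monomer + initiator -> living end + monomer in chains; free monomer + living end -> monomer in chains + living end; living end + transfer agent -> dead chain; 2 initiator -> spent initiator A; initiator + impurity -> spent initiator B
- the earlier runs do not show the number of chains; that part of a forecast is a guess
* which of the two ends with the longer chains by the average number of monomer units in a chain (chains begun, living or dead) ("neither" if they lie within 10%) (east / north-east / neither)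
* average number of monomer units in a chain (chains begun, living or dead) at the end, east
* average number of monomer units in a chain (chains begun, living or dead) at the end, north-east

At one moment, the fractional fall of free monomer and that of transfer agent each carry the same concentration of living ends, which cancels in their ratio. So, apart from the free monomer spent on starting chains, the stop number, ln(charge/left) of free monomer, keeps a fixed ratio to the same logarithm for transfer agent while the concentrations drift. Each dead chain takes one transfer agent, so this ratio turns a stop number into chains begun.

The first way reads the plateaus: 1.21 in amber and 2.25 in violet. If free monomer competes for initiator with a half-share at 0.0576 M, and a full share spends the whole charge on chains, the selectivity factor r, the fixed ratio of the two logarithms, reads 3.55. On this reckoning violet began 2.35 mM of chains.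

The second way reads the tails, whose time constants, 6.55 min in amber and 13.2 min in violet, go inversely with the transfer agent left. That gives violet 3.43 mM, more than the 3.0 mM of initiator charged. The tail cheats: violet's last step in stop number is 0.0822, and the scatter of that step is about half of it.

The plateau way gives, as this reckoning's own lengths, 22.5 for east and 56.0 for north-east.

The forecast names north-east, with 28 (20 to 38) for east and 64 (47 to 85) for north-east, noting that “chains do not scale with monomer”. Both its lengths stand above those reckoned here.

The flasks give north-east, with 24.9 for east and 60.1 for north-east.

    free monomer + initiator → living end + monomer in chains (k = 2.40 L mol⁻¹ s⁻¹)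
    free monomer + living end → monomer in chains + living end, rate k2*[living end]*[free monomer] (k = 2.10 L mol⁻¹ s⁻¹)
    living end + transfer agent → dead chain (kL = 0.530 L mol⁻¹ s⁻¹)
    2 initiator → spent initiator A (k = 29.0 L mol⁻¹ s⁻¹)
    initiator + impurity → spent initiator B (k = 8.10 L mol⁻¹ s⁻¹)

The charge of free monomer is the main reason for the gap: with the difference in free monomer taken away, north-east ends at 24.9. The simulated 8.92% of free monomer in north-east, put through r, gives 55.3 units against the 60.1 that flask shows. A neighbour of north-east with 7.5 × 10⁻⁴ M of initiator keeps 57.3% of its free monomer, which through r gives 88.2 units, and its simulated length is 98.4.

All runs stem from a simulated flask with made-up constants, noise included.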